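**Retrosynthetic overview**
1. Vibsanin E ⇒ vibsanin C. The last step is a BF3-triggered cation–olefin cyclisation that closes the cyclohexane (C2–C14) and the oxane (C15–O) together.
2. Vibsanin C ⇒ an 11-membered trienone of vibsanin B constitution. A transannular oxy-Cope shift contracts 11 → 7 and sets C5, C10 and the E enol ester.
3. 11-membered ring ⇒ acyclic vinyl bromide/vinylstannane + CO (carbonylative Stille, C4 is the CO carbon), run in the same flask as the Cope shift.
4. Acyclic chain ⇒ Claisen rearrangement (C9 → C11 chirality transfer builds the quaternary centre) and SN2 opening of a Sharpless-derived C7–C8 oxirane by senecioic acid.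
5. Ring order: 11-membered carbocycle → cycloheptene → cyclohexane + oxane. Building blocks: a C6 enynol, homoprenyl bromide, propyne, ethyl vinyl ether, a bromo ylide, senecioic acid and CO.

Assumption: vibsane numbering (C1–C20) is used for all intermediates, and compound 1 is bought as the pure E isomer.

**Step 1**
Reactants: 1 (E)-3-methylpent-2-en-4-yn-1-ol
Product: 2 [(2S,3S)-3-ethynyl-3-methyloxiran-2-yl]methanol
Conditions: Ti(OiPr)4 (10 mol %), L-(+)-diethyl tartrate (12 mol %), t-BuOOH (2 equiv), 4 Å MS, CH2Cl2, −20 °C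
Reagents that add atoms: tert-butyl hydroperoxide, CC(C)(C)OO
Why: In this Sharpless asymmetric epoxidation the titanium–L-(+)-tartrate complex attacks the same alkene face as in the geraniol to (2S,3S)-epoxygeraniol case, which sets 7S,8S from the E alkene (ethynyl trans to CH2OH) and leaves the alkyne untouched.

**Step 2**
Reactants: 2 [(2S,3S)-3-ethynyl-3-methyloxiran-2-yl]methanol
Product: 3 (2R,3S)-3-ethynyl-3-methyloxirane-2-carbaldehyde
Conditions: TEMPO (10 mol %), PhI(OAc)2 (1.1 equiv), CH2Cl2, 0 → 23 °C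
Reagents that add atoms: none
Why: The TEMPO/oxoammonium oxidation stops at the aldehyde under near-neutral conditions that spare the oxirane, the alkyne and both stereocentres (the C8 descriptor becomes R only through CIP priorities).

**Step 3**
Reactants: 4 5-bromo-2-methylpent-2-ene
Product: 8 (1Z)-1-iodo-2,6-dimethylhepta-1,5-diene, via homoprenylmagnesium bromide 5 (not isolated), via homoprenylcopper 6 (not isolated), via Z-alkenylcopper 7 (not isolated)
Conditions: Mg, Et2O, 35 °C; CuBr·SMe2, Me2S/Et2O, −45 °C; propyne, −25 °C; I2, −50 → 0 °C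
Reagents that add atoms: propyne, CC#C; iodine, [I][I]
Why: In this Normant carbocupration the alkylcopper adds syn across propyne (carbon to the internal position, copper to the terminal one), and iodinolysis with retention fixes the Z trisubstituted alkene needed for the later chirality transfer.

**Step 4**
Reactants: 8 (1Z)-1-iodo-2,6-dimethylhepta-1,5-diene; 3 (2R,3S)-3-ethynyl-3-methyloxirane-2-carbaldehyde
Product: 10 (1S,2Z)-1-[(2S,3S)-3-ethynyl-3-methyloxiran-2-yl]-3,7-dimethylocta-2,6-dien-1-ol, via Z-alkenyllithium 9 (not isolated)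
Conditions: t-BuLi (2.0 equiv per 8), Et2O, −78 °C; then 3, −78 °C
Reagents that add atoms: none
Why: Iodine–lithium exchange keeps the alkene geometry, and the non-chelated alkenyllithium adds to the α,β-epoxy aldehyde in the Felkin–Anh sense (anti to the oxirane C–O bond) to give mainly the anti (erythro) 9S carbinol, because carbonyl addition at −78 °C outruns alkyne deprotonation.

**Step 5**
Reactants: 10 (1S,2Z)-1-[(2S,3S)-3-ethynyl-3-methyloxiran-2-yl]-3,7-dimethylocta-2,6-dien-1-ol
Product: 11 (2S,3S)-2-[(1S,2Z)-1-(ethenyloxy)-3,7-dimethylocta-2,6-dien-1-yl]-3-ethynyl-3-methyloxirane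
Conditions: ethyl vinyl ether (solvent), Hg(OAc)2 (20 mol %), reflux
Reagents that add atoms: ethyl vinyl ether, C=COCC
Why: Mercury-catalysed vinyl transetherification O-vinylates the only hydroxyl without breaking the C9–O bond, so 9S is kept, and the method tolerates terminal alkynes and oxiranes.

**Step 6**
Reactants: 11 (2S,3S)-2-[(1S,2Z)-1-(ethenyloxy)-3,7-dimethylocta-2,6-dien-1-yl]-3-ethynyl-3-methyloxirane
Product: 13 ethyl (2Z,5S)-2-bromo-5-{(E)-2-[(2S,3S)-3-ethynyl-3-methyloxiran-2-yl]ethenyl}-5,9-dimethyldeca-2,8-dienoate, via Claisen aldehyde 12 (not isolated)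
Conditions: Ph3P=C(Br)CO2Et (1.5 equiv), toluene, 120 °C, sealed tube
Reagents that add atoms: ethyl 2-bromo-2-(triphenyl-λ5-phosphanylidene)acetate, CCOC(=O)C(Br)=P(c1ccccc1)(c1ccccc1)c1ccccc1
Why: The Claisen [3,3] rearrangement runs through a chair with the oxiranyl group pseudo-equatorial, which gives the E C9=C10 alkene and transfers 9S suprafacially onto the Z alkene to create quaternary 11S, and the aldehyde is trapped at once by Wittig olefination with the stabilised bromo ylide (ester trans, bromine cis to the chain, Z).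

**Step 7**
Reactants: 13 ethyl (2Z,5S)-2-bromo-5-{(E)-2-[(2S,3S)-3-ethynyl-3-methyloxiran-2-yl]ethenyl}-5,9-dimethyldeca-2,8-dienoate
Product: 14 (2Z,5S)-2-bromo-5-{(E)-2-[(2S,3S)-3-ethynyl-3-methyloxiran-2-yl]ethenyl}-5,9-dimethyldeca-2,8-dien-1-ol
Conditions: i-Bu2AlH (2.3 equiv), CH2Cl2, −78 °C; Rochelle salt work-up
Reagents that add atoms: none
Why: This 1,2-reduction of the conjugated ester at −78 °C is faster than any attack on the oxirane, the vinyl bromide or the alkyne, and no stereocentre is involved.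

**Step 8**
Reactants: 14 (2Z,5S)-2-bromo-5-{(E)-2-[(2S,3S)-3-ethynyl-3-methyloxiran-2-yl]ethenyl}-5,9-dimethyldeca-2,8-dien-1-ol; 15 3-methylbut-2-enoic acid (senecioic acid)
Product: 16 (3S,4R,5E,7S,9Z)-10-bromo-3,11-dihydroxy-3,7-dimethyl-7-(4-methylpent-3-en-1-yl)undeca-5,9-dien-1-yn-4-yl 3-methylbut-2-enoate
Conditions: 15 (4 equiv), Cs2CO3 (0.5 equiv), DMF, 60 °C
Reagents that add atoms: none
Why: In this carboxylate SN2 opening of a vinyl oxirane, C8 is secondary and allylic while C7 is fully substituted and deactivated by the ethynyl group and C10 is neopentylic, so senecioate attacks C8 with inversion (8S → 8R), the C7–O bond stays (7S), and the excess acid protonates the tertiary alkoxide before acyl migration.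

**Step 9**
Reactants: 16 (3S,4R,5E,7S,9Z)-10-bromo-3,11-dihydroxy-3,7-dimethyl-7-(4-methylpent-3-en-1-yl)undeca-5,9-dien-1-yn-4-yl 3-methylbut-2-enoate
Product: 17 (1E,3S,4R,5E,7S,9Z)-10-bromo-3,11-dihydroxy-3,7-dimethyl-7-(4-methylpent-3-en-1-yl)-1-(tributylstannyl)undeca-1,5,9-trien-4-yl 3-methylbut-2-enoate
Conditions: PdCl2(PPh3)2 (3 mol %), Bu3SnH (1.2 equiv, slow addition), THF, 0 °C
Reagents that add atoms: tributyltin hydride, CCCC[SnH](CCCC)CCCC
Why: Palladium-catalysed syn hydrostannation puts tin on the terminal carbon, away from the fully substituted carbinol, to give the E stannane, and it is much faster than insertion into a Z monobromoalkene or ionisation of the hindered allylic ester.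

**Step 10**
Reactants: 17 (1E,3S,4R,5E,7S,9Z)-10-bromo-3,11-dihydroxy-3,7-dimethyl-7-(4-methylpent-3-en-1-yl)-1-(tributylstannyl)undeca-1,5,9-trien-4-yl 3-methylbut-2-enoate
Product: 20 vibsanin C, via macrocyclic trienone 18 (not isolated), via Z-enol 19 (not isolated)
Conditions: Pd2(dba)3 (5 mol %), AsPh3 (40 mol %), CO (1 atm), 1,4-dioxane (1 mM, 17 added over 10 h), 80 °C; then Ar purge, 100 °C, 4 h
Reagents that add atoms: carbon monoxide, [C-]#[O+]
Why: The carbonylative Stille macrocyclisation (both alkene geometries retained, no base present) closes the 11-membered cross-conjugated dienone, and its strain-releasing transannular oxy-Cope [3,3] shift, through the chair with the C8 acyloxy and C7 methyl groups pseudo-equatorial, converts the E,E-1,5-diene into the trans 5R,10S cycloheptene bearing an E enol ester, after which enol-to-ketone tautomerisation makes the shift irreversible.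

**Step 11**
Reactants: 20 vibsanin C
Product: 21 vibsanin E
Conditions: BF3·OEt2 (0.3 equiv), CH2Cl2, −78 °C
Reagents that add atoms: none
Why: In this biomimetic Lewis-acid cation–olefin (Prins-type conjugate) cyclisation the prenyl alkene tethered on C11 attacks the activated enone at C2 through a chair-like transition state (2S,14R), the C15 cation is captured by the C18 hydroxyl, and protonation of the boron enolate gives the cis-fused oxane (3S).

**Compound list**
1 | (E)-3-methylpent-2-en-4-yn-1-ol | C#C/C(C)=C/CO | starting material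
2 | [(2S,3S)-3-ethynyl-3-methyloxiran-2-yl]methanol | C#C[C@]1(C)O[C@H]1CO | intermediate
3 | (2R,3S)-3-ethynyl-3-methyloxirane-2-carbaldehyde | C#C[C@]1(C)O[C@H]1C=O | intermediate
4 | 5-bromo-2-methylpent-2-ene | CC(C)=CCCBr | starting material
5 | (4-methylpent-3-en-1-yl)magnesium bromide | CC(C)=CCC[Mg]Br | intermediate
6 | (4-methylpent-3-en-1-yl)copper | CC(C)=CCC[Cu] | intermediate
7 | [(1Z)-2,6-dimethylhepta-1,5-dien-1-yl]copper | [Cu]/C=C(/C)CCC=C(C)C | intermediate
8 | (1Z)-1-iodo-2,6-dimethylhepta-1,5-diene | I/C=C(/C)CCC=C(C)C | intermediate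
9 | [(1Z)-2,6-dimethylhepta-1,5-dien-1-yl]lithium | [Li]/C=C(/C)CCC=C(C)C | intermediate
10 | (1S,2Z)-1-[(2S,3S)-3-ethynyl-3-methyloxiran-2-yl]-3,7-dimethylocta-2,6-dien-1-ol (7S,8S,9S) | C#C[C@]1(C)O[C@H]1[C@@H](O)/C=C(/C)CCC=C(C)C | intermediate
11 | (2S,3S)-2-[(1S,2Z)-1-(ethenyloxy)-3,7-dimethylocta-2,6-dien-1-yl]-3-ethynyl-3-methyloxirane | C#C[C@]1(C)O[C@H]1[C@@H](OC=C)/C=C(/C)CCC=C(C)C | intermediate
12 | (3S)-3-{(E)-2-[(2S,3S)-3-ethynyl-3-methyloxiran-2-yl]ethenyl}-3,7-dimethyloct-6-enal | C#C[C@]1(C)O[C@H]1/C=C/[C@@](C)(CCC=C(C)C)CC=O | intermediate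
13 | ethyl (2Z,5S)-2-bromo-5-{(E)-2-[(2S,3S)-3-ethynyl-3-methyloxiran-2-yl]ethenyl}-5,9-dimethyldeca-2,8-dienoate | C#C[C@]1(C)O[C@H]1/C=C/[C@@](C)(CCC=C(C)C)C/C=C(\Br)C(=O)OCC | intermediate
14 | (2Z,5S)-2-bromo-5-{(E)-2-[(2S,3S)-3-ethynyl-3-methyloxiran-2-yl]ethenyl}-5,9-dimethyldeca-2,8-dien-1-ol | C#C[C@]1(C)O[C@H]1/C=C/[C@@](C)(CCC=C(C)C)C/C=C(\Br)CO | intermediate
15 | 3-methylbut-2-enoic acid | CC(C)=CC(=O)O | starting material
16 | (3S,4R,5E,7S,9Z)-10-bromo-3,11-dihydroxy-3,7-dimethyl-7-(4-methylpent-3-en-1-yl)undeca-5,9-dien-1-yn-4-yl 3-methylbut-2-enoate (7S,8R,11S) | C#C[C@](C)(O)[C@H](OC(=O)C=C(C)C)/C=C/[C@@](C)(CCC=C(C)C)C/C=C(\Br)CO | intermediate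
17 | (1E)-1-tributylstannyl alkene derived from 16 | CCCC[Sn](CCCC)(CCCC)/C=C/[C@](C)(O)[C@H](OC(=O)C=C(C)C)/C=C/[C@@](C)(CCC=C(C)C)C/C=C(\Br)CO | intermediate
18 | (1R,2S,3E,6Z,9S,10E)-2-hydroxy-6-(hydroxymethyl)-2,9-dimethyl-9-(4-methylpent-3-en-1-yl)-5-oxocycloundeca-3,6,10-trien-1-yl 3-methylbut-2-enoate (vibsanin B constitution; 7S,8R,11S) | O=C1/C=C/[C@](C)(O)[C@H](OC(=O)C=C(C)C)/C=C/[C@@](C)(CCC=C(C)C)C/C=C1/CO | intermediate
19 | Z-enol tautomer of vibsanin C | C/C(O)=C/[C@@H]1C(=O)C(CO)=CC[C@](C)(CCC=C(C)C)[C@H]1/C=C/OC(=O)C=C(C)C | intermediate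
20 | vibsanin C (5S,10S,11S) | CC(=O)C[C@@H]1C(=O)C(CO)=CC[C@](C)(CCC=C(C)C)[C@H]1/C=C/OC(=O)C=C(C)C | intermediate
21 | vibsanin E (2S,3S,5S,10S,11S,14R) | CC(=O)C[C@@H]1C(=O)[C@@H]2COC(C)(C)[C@@H]3CC[C@@](C)(C[C@@H]32)[C@H]1/C=C/OC(=O)C=C(C)C | target

**Step count:** 11 steps in total. The longest linear sequence is 10 steps (steps 1, 2 and 4–11).

**Three steps most likely to fail**

Step 10 (macrocyclisation/oxy-Cope).
- Risks: closure of a strained 11-membered ring from a sluggish vinyl bromide; capture of the acyl-palladium species by the neighbouring hydroxyl; ionisation of the allylic ester.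
- The fallback sets out from 16 and comes back at 18.
- Lindlar semihydrogenation (Pd/CaCO3 poisoned with Pb(OAc)2, quinoline, H2) gives the 1-ene analogue of 16 F1.
- An intermolecular, and therefore much easier, carbonylative Stille coupling with tributyl(vinyl)stannane (Pd2(dba)3, AsPh3, CO) gives the divinyl ketone F2.
- Ring-closing metathesis at high dilution with second-generation Hoveyda–Grubbs catalyst closes C5=C6 to give 18. The trisubstituted alkenes are spectators and no five- or six-membered ring can form.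
- Compound 18 is then heated to 20 as in step 10.

Step 8 (oxirane opening by a weak nucleophile).
- Risks: low rate; loss of regiocontrol or stereospecificity.
- The fallback sets out from 14 and comes back at 16.
- Silylation (TBDPSCl, imidazole) gives the TBDPS ether of 14 F3.
- Acid-catalysed hydrolysis (cat. HClO4, THF–H2O, 0 °C) opens the allylic C8 position with inversion to the 7,8-diol F4.
- Acylation of the secondary hydroxyl only (3-methylbut-2-enoyl chloride, DMAP, pyridine; the tertiary carbinol is inert) gives the 8-O-senecioate TBDPS ether F5.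
- Bu4NF/AcOH then liberates 16.

Step 4 (facial selectivity at C9).
- Risk: additions to epoxy aldehydes are often only modestly selective.
- The fallback sets out from 3 and 8 and comes back at 10.
- The unselective adduct mixture of 10 and the C9 epimer of 10 F6 is oxidised with MnO2 (CH2Cl2, 23 °C) to the epoxy enone F7.
- Reduction with Zn(BH4)2 (Et2O, −78 → 0 °C) follows. Zinc chelates the carbonyl and oxirane oxygens and hydride enters from the face opposite C7.
- The centre is thus set by chelate-controlled hydride delivery, which gives the anti (erythro) carbinol 10.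

**Further compounds**
F1 | step 10 | 1-ene analogue of 16, (3S,4R,5E,7S,9Z)-10-bromo-3,11-dihydroxy-3,7-dimethyl-7-(4-methylpent-3-en-1-yl)undeca-1,5,9-trien-4-yl 3-methylbut-2-enoate | C=C[C@](C)(O)[C@H](OC(=O)C=C(C)C)/C=C/[C@@](C)(CCC=C(C)C)C/C=C(\Br)CO
F2 | step 10 | divinyl ketone (acryloyl group in place of bromine in F1) | C=C[C@](C)(O)[C@H](OC(=O)C=C(C)C)/C=C/[C@@](C)(CCC=C(C)C)C/C=C(\C(=O)C=C)CO
F3 | step 8 | TBDPS ether of 14 | C#C[C@]1(C)O[C@H]1/C=C/[C@@](C)(CCC=C(C)C)C/C=C(\Br)CO[Si](c1ccccc1)(c1ccccc1)C(C)(C)C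
F4 | step 8 | 7,8-diol (7S,8R,11S) | C#C[C@](C)(O)[C@H](O)/C=C/[C@@](C)(CCC=C(C)C)C/C=C(\Br)CO[Si](c1ccccc1)(c1ccccc1)C(C)(C)C
F5 | step 8 | 8-O-senecioate TBDPS ether | C#C[C@](C)(O)[C@H](OC(=O)C=C(C)C)/C=C/[C@@](C)(CCC=C(C)C)C/C=C(\Br)CO[Si](c1ccccc1)(c1ccccc1)C(C)(C)C
F6 | step 4 | C9 epimer of 10 (7S,8S,9R) | C#C[C@]1(C)O[C@H]1[C@H](O)/C=C(/C)CCC=C(C)C
F7 | step 4 | epoxy enone, (2Z)-1-[(2R,3S)-3-ethynyl-3-methyloxiran-2-yl]-3,7-dimethylocta-2,6-dien-1-one | C#C[C@]1(C)O[C@H]1C(=O)/C=C(/C)CCC=C(C)C
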